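**Retrosynthetic overview**
1. Target ⇒ semi-hydrogenation of a 2-ynoate over Pd/CaCO3–Pb(OAc)2; the ynoate ⇒ esterification of the C8 alcohol of the lactone core with (R)-4-silyloxydec-2-ynoic acid (from heptanal and methyl propiolate).
2. Lactone core (C4 acetate, C5/C6 diol masked as an acetonide) ⇒ protecting-group exchange on the ring-closure product.
3. The nine-membered lactone (the only ring of the target, formed first; the dioxolane is a temporary second ring) ⇒ C5–C6 bond by SmI2 ketyl–carbonyl (pinacol) macrocyclisation of an ester-tethered keto-aldehyde, which also creates C5 and C6.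
4. Keto-aldehyde ⇒ addition of a storable tartrate Z-crotylboronate (from cis-but-2-ene) to the α-acyloxy aldehyde derived from the (S)-but-3-en-2-yl ester of a levulinic-type keto acid (C7, C8), then alkene cleavage.
5. Keto acid (C2–C5) ⇒ Z-crotylboration of methacrolein with an Ipc2B reagent (C3, C4), benzylation, oxidative cleavage of both alkenes.

Assumption: ring atoms are numbered O1, C2 (lactone C=O) to C9 (CH–CH3 on O1); read from the SMILES the target is 3R,4R,5R,6S,7S,8R,9S with a (2Z,4R)-4-hydroxydec-2-enoate on O8.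

**Route**

Step 1
Reactants: 1 methacrolein (2-methylprop-2-enal); 2 cis-but-2-ene
Product: 4 (3R,4S)-2,4-dimethylhexa-1,5-dien-3-ol, via Z-crotyl-diisopinocampheylborane 3 (not isolated)
Conditions: 2, n-BuLi, KOt-Bu, THF, −78 to −45 °C; (+)-Ipc2BOMe, −78 °C; BF3·OEt2; then 1, −78 °C; NaOH, H2O2, 0 °C to rt
Reagents that add atoms: (+)-B-methoxydiisopinocampheylborane, COB([C@H]1C[C@H]2C[C@@H]([C@@H]1C)C2(C)C)[C@H]1C[C@H]2C[C@@H]([C@@H]1C)C2(C)C (its Ipc2B unit is carried in 3 only)
Why: Brown asymmetric crotylboration through a closed chair transition state, a reagent class that gives high enantioselectivity with enals, in which the Z-crotyl geometry gives the syn methyl/hydroxyl pair and the Ipc ligands derived from (−)-α-pinene direct attack on the Re face of the aldehyde, setting 3R and 4S (the future C4 and C3).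

Step 2
Reactants: 4 (3R,4S)-2,4-dimethylhexa-1,5-dien-3-ol
Product: 5 (3R,4S)-3-(benzyloxy)-2,4-dimethylhexa-1,5-diene
Conditions: NaH, BnBr, Bu4NI (cat.), THF/DMF, 0 °C to rt
Reagents that add atoms: benzyl bromide, BrCc1ccccc1
Why: Williamson etherification of the sodium alkoxide, which touches no stereocentre and installs an ether that can chelate in the ring closure.

Step 3
Reactants: 5 (3R,4S)-3-(benzyloxy)-2,4-dimethylhexa-1,5-diene
Product: 7 (2R,3R)-3-(benzyloxy)-2-methyl-4-oxopentanoic acid, via keto-aldehyde 6 (not isolated)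
Conditions: O3, MeCN/H2O 9:1, 0 °C; then NaClO2, NaH2PO4, 0 °C to rt
Reagents that add atoms: ozone, [O-][O+]=O; sodium chlorite, [Na+].[O-]Cl=O
Why: Ozonolysis in wet acetonitrile (water traps the carbonyl oxides, so both C=C bonds give carbonyl groups directly) followed in the same pot by Pinnick-type chlorite oxidation, which converts only the aldehyde into the acid under mildly acidic conditions that do not epimerise the α-centres, while the isopropenyl group becomes the methyl ketone.

Step 4
Reactants: 7 (2R,3R)-3-(benzyloxy)-2-methyl-4-oxopentanoic acid; 8 (S)-but-3-en-2-ol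
Product: 9 (S)-but-3-en-2-yl (2R,3R)-3-(benzyloxy)-2-methyl-4-oxopentanoate
Conditions: DCC, DMAP (0.1 equiv), CH2Cl2, 0 °C to rt
Reagents that add atoms: none
Why: Steglich esterification (carbodiimide activation with DMAP acyl transfer), which couples γ-keto acids of the levulinic type cleanly and does not break the C–O bond of 8, so C9 keeps its S configuration.

Step 5
Reactants: 9 (S)-but-3-en-2-yl (2R,3R)-3-(benzyloxy)-2-methyl-4-oxopentanoate
Product: 11 (S)-1-oxopropan-2-yl (2R,3R)-3-(benzyloxy)-2-methyl-4-oxopentanoate, via ozonide 10 (not isolated)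
Conditions: O3, CH2Cl2, −78 °C; then PPh3, −78 °C to rt
Reagents that add atoms: ozone, [O-][O+]=O
Why: Ozonolysis with reductive phosphine work-up cleaves the only alkene to the α-acyloxy aldehyde under neutral, cold conditions, so the adjacent stereocentre is not epimerised.

Step 6
Reactants: 2 cis-but-2-ene
Product: 12 diisopropyl (4S,5S)-2-[(2Z)-but-2-en-1-yl]-1,3,2-dioxaborolane-4,5-dicarboxylate (the (S,S)-tartrate Z-crotylboronate)
Conditions: 2, n-BuLi, KOt-Bu, THF, −78 to −45 °C; B(Oi-Pr)3, −78 °C; 1 M aq. HCl (NaCl-saturated), Et2O, diisopropyl D-(−)-tartrate; MgSO4; kept as a titrated toluene solution over 4 Å MS at −20 °C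
Reagents that add atoms: triisopropyl borate, CC(C)OB(OC(C)C)OC(C)C; diisopropyl (2S,3S)-tartrate, CC(C)OC(=O)[C@@H](O)[C@H](O)C(=O)OC(C)C
Why: Schlosser metalation of cis-but-2-ene gives configurationally stable Z-crotylpotassium, which is trapped by the borate at −78 °C and transesterified with the tartrate on acidic work-up (Roush tartrate crotylboronate preparation), keeping the Z geometry and giving a storable reagent; no stereocentre is formed.

Step 7
Reactants: 11 (S)-1-oxopropan-2-yl (2R,3R)-3-(benzyloxy)-2-methyl-4-oxopentanoate; 12 diisopropyl (4S,5S)-2-[(2Z)-but-2-en-1-yl]-1,3,2-dioxaborolane-4,5-dicarboxylate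
Product: 13 (2S,3R,4S)-3-hydroxy-4-methylhex-5-en-2-yl (2R,3R)-3-(benzyloxy)-2-methyl-4-oxopentanoate
Conditions: 12 (1.5 equiv), 4 Å MS, toluene, −78 °C, 12 h; then pH 7 phosphate buffer, 0 °C
Reagents that add atoms: none
Why: Roush asymmetric crotylboration through a closed chair transition state, in which the Z-crotyl geometry gives the syn C7-methyl/C8-hydroxyl pair and the (S,S)-tartrate ester (Re-face attack) is matched with the Felkin–Anh/Cornforth preference of the α-acyloxy aldehyde for the 8,9-anti product, setting C8 (R) and C7 (S), while the boronate reacts far faster with the aldehyde than with the ketone or esters at −78 °C and needs only a neutral, non-oxidative work-up that avoids 1,2-acyl migration.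

Step 8
Reactants: 13 (2S,3R,4S)-3-hydroxy-4-methylhex-5-en-2-yl (2R,3R)-3-(benzyloxy)-2-methyl-4-oxopentanoate
Product: 14 (2S,3R,4S)-3-[(tert-butyldimethylsilyl)oxy]-4-methylhex-5-en-2-yl (2R,3R)-3-(benzyloxy)-2-methyl-4-oxopentanoate
Conditions: TBSOTf, 2,6-lutidine, CH2Cl2, −78 °C
Reagents that add atoms: tert-butyldimethylsilyl triflate, CC(C)(C)[Si](C)(C)OS(=O)(=O)C(F)(F)F
Why: Silyl triflate silylation of the only hydroxyl group at −78 °C, fast enough to outrun acyl migration and enol silylation of the ketone, giving the bulky non-chelating ether wanted for the ring closure.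

Step 9
Reactants: 14 (2S,3R,4S)-3-[(tert-butyldimethylsilyl)oxy]-4-methylhex-5-en-2-yl (2R,3R)-3-(benzyloxy)-2-methyl-4-oxopentanoate
Product: 16 (2S,3R,4R)-3-[(tert-butyldimethylsilyl)oxy]-4-methyl-5-oxopentan-2-yl (2R,3R)-3-(benzyloxy)-2-methyl-4-oxopentanoate, via ozonide 15 (not isolated)
Conditions: O3, CH2Cl2, −78 °C; then PPh3, −78 °C to rt
Reagents that add atoms: ozone, [O-][O+]=O
Why: Ozonolysis with reductive work-up unmasks the C6 aldehyde while benzyl and silyl ethers survive at −78 °C, and the α-methyl aldehyde is used at once to avoid epimerisation.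

Step 10
Reactants: 16 (2S,3R,4R)-3-[(tert-butyldimethylsilyl)oxy]-4-methyl-5-oxopentan-2-yl (2R,3R)-3-(benzyloxy)-2-methyl-4-oxopentanoate
Product: 17 (3R,4R,5R,6S,7S,8R,9S)-4-(benzyloxy)-8-[(tert-butyldimethylsilyl)oxy]-5,6-dihydroxy-3,5,7,9-tetramethyloxonan-2-one
Conditions: SmI2 (5 equiv, 0.05 M), THF, 25 °C, 16 added by syringe pump over 8 h (final 2 mM); then aq. NH4Cl
Reagents that add atoms: none
Why: Proposed new method: single-electron transfer from SmI2 to the aldehyde gives a samarium ketyl radical whose trivalent samarium centre also binds the C5 ketone oxygen and the neighbouring benzyl ether oxygen, so that the C6 radical adds to the ketone carbon within a chelate and a second electron transfer traps the alkoxy radical as the samarium diolate, closing the nine-membered ring under high dilution; chelate (Cram) attack on the ketone puts the C5 hydroxyl syn to the C4 benzyloxy group (5R) and Felkin–Anh approach at the α-methyl ketyl carbon, next to the non-chelating silyl ether, puts the C6 hydroxyl syn to the C7 methyl (6S); without HMPA or a proton source the esters and the α-benzyloxy ketone are reduced far more slowly than the aldehyde; the closest known reactions are SmI2 pinacol cyclisations of keto-aldehydes to five- to eight-membered cis-diols (α-alkoxy dicarbonyls from sugars included) and SmI2-mediated closures of eight- and nine-membered lactones.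

Step 11
Reactants: 17 (3R,4R,5R,6S,7S,8R,9S)-4-(benzyloxy)-8-[(tert-butyldimethylsilyl)oxy]-5,6-dihydroxy-3,5,7,9-tetramethyloxonan-2-one
Product: 18 5,6-O-isopropylidene acetal of 17 (all centres as in 17)
Conditions: Me2C(OMe)2, PPTS (cat.), CH2Cl2, rt
Reagents that add atoms: 2,2-dimethoxypropane, COC(C)(C)OC
Why: Acid-catalysed transacetalisation (acetonide formation) on the only diol, masking both new hydroxyl groups so that C4 and C8 can be acylated one after the other.

Step 12
Reactants: 18 5,6-O-isopropylidene acetal of 17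
Product: 19 C4 alcohol (18 with the benzyl ether replaced by a free hydroxyl)
Conditions: H2 (1 atm), Pd(OH)2/C, EtOAc, rt
Reagents that add atoms: none
Why: Catalytic hydrogenolysis of the benzyl ether, to which the lactone, silyl ether and acetonide are inert, at a stage where the molecule has no C=C bond.

Step 13
Reactants: 19 C4 alcohol
Product: 20 C4 acetate of 19
Conditions: Ac2O, DMAP (cat.), pyridine, CH2Cl2, 0 °C to rt
Reagents that add atoms: acetic anhydride, CC(=O)OC(C)=O
Why: DMAP-catalysed acetylation (nucleophilic acyl-transfer catalysis) of the single free hydroxyl group, kept short and with pyridine as the only base to avoid β-elimination of the new β-acetoxy lactone.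

Step 14
Reactants: 20 C4 acetate
Product: 21 C8 alcohol (20 with the silyl ether replaced by a free hydroxyl)
Conditions: HF·pyridine, pyridine, THF, 0 °C to rt
Reagents that add atoms: none
Why: Fluoride-mediated desilylation under buffered acidic conditions, which leaves acetonide, acetate and lactone untouched and avoids the alkoxide-driven acyl shifts a basic fluoride source could cause.

Step 15
Reactants: 22 heptanal; 23 methyl propiolate
Product: 25 methyl (R)-4-hydroxydec-2-ynoate, via ethylzinc acetylide 24 (not isolated)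
Conditions: 23, Et2Zn, HMPA, CH2Cl2, rt; (S)-BINOL (40 mol %), Ti(OiPr)4; then 22, rt; aq. NH4Cl
Reagents that add atoms: diethylzinc, CC[Zn]CC (its EtZn unit is carried in 24 only)
Why: Catalytic asymmetric alkynylzinc addition to an aldehyde (BINOL–Ti(OiPr)4 system of Pu, with HMPA letting the propiolate form its zinc acetylide at room temperature), in which (S)-BINOL directs addition to the Si face of heptanal and sets 4R.

Step 16
Reactants: 25 methyl (R)-4-hydroxydec-2-ynoate
Product: 26 methyl (R)-4-[(triethylsilyl)oxy]dec-2-ynoate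
Conditions: TESCl, imidazole, DMF, 0 °C
Reagents that add atoms: chlorotriethylsilane, CC[Si](Cl)(CC)CC
Why: Standard silylation of the propargylic alcohol, giving an ether that the mild acid of the acetonide removal will later cleave as well.

Step 17
Reactants: 26 methyl (R)-4-[(triethylsilyl)oxy]dec-2-ynoate
Product: 27 (R)-4-[(triethylsilyl)oxy]dec-2-ynoic acid
Conditions: LiOH, THF/H2O, 0 °C; then aq. HCl to pH 4
Reagents that add atoms: lithium hydroxide, [Li+].[OH-]
Why: Saponification of the methyl ester at 0 °C, which the conjugated alkyne and the silyl ether tolerate for the short time needed.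

Step 18
Reactants: 21 C8 alcohol; 27 (R)-4-[(triethylsilyl)oxy]dec-2-ynoic acid
Product: 28 C8 ester of 21 with acid 27
Conditions: DCC, DMAP (cat.), CH2Cl2, −20 to 0 °C
Reagents that add atoms: none
Why: Steglich esterification of the only free hydroxyl with a sterically small alkynoic acid, run cold with catalytic DMAP to suppress conjugate addition to the ynoate.

Step 19
Reactants: 28 C8 ynoate ester
Product: 29 (3R,4R,5R,6S,7S,8R,9S)-4-acetoxy-5,6-dihydroxy-3,5,7,9-tetramethyl-2-oxooxonan-8-yl (R)-4-hydroxydec-2-ynoate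
Conditions: CF3CO2H/H2O/THF 1:1:4, 0 °C to rt
Reagents that add atoms: none
Why: Acid-catalysed hydrolysis of the acetonide and the silyl ether, done at the alkyne stage because a 4-hydroxy-2-ynoate cannot close to a butenolide, while lactone, acetate and ynoate esters survive cold aqueous acid.

Step 20
Reactants: 29 deprotected ynoate
Product: 30 (3R,4R,5R,6S,7S,8R,9S)-4-acetoxy-5,6-dihydroxy-3,5,7,9-tetramethyl-2-oxooxonan-8-yl (2Z,4R)-4-hydroxydec-2-enoate (CNP0240788.3)
Conditions: H2 (1 atm), Pd/CaCO3 poisoned with Pb(OAc)2 (Lindlar catalyst), quinoline, EtOAc, rt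
Reagents that add atoms: none
Why: Lindlar semi-hydrogenation, in which syn delivery of H2 on the poisoned palladium surface gives only the Z-alkene, run last and under neutral conditions so that the Z-4-hydroxy-enoate never meets acid or base that would close it to a butenolide.

**Compound list**
1 | methacrolein (2-methylprop-2-enal) | C=C(C)C=O | starting material
2 | cis-but-2-ene | C/C=C\C | starting material
3 | Z-crotyl-diisopinocampheylborane (Ipc groups from (−)-α-pinene) | C/C=C\CB([C@H]1C[C@H]2C[C@@H]([C@@H]1C)C2(C)C)[C@H]1C[C@H]2C[C@@H]([C@@H]1C)C2(C)C | intermediate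
4 | (3R,4S)-2,4-dimethylhexa-1,5-dien-3-ol | C=C(C)[C@H](O)[C@@H](C)C=C | intermediate
5 | (3R,4S)-3-(benzyloxy)-2,4-dimethylhexa-1,5-diene | C=C(C)[C@H](OCc1ccccc1)[C@@H](C)C=C | intermediate
6 | (2R,3R)-3-(benzyloxy)-2-methyl-4-oxopentanal | CC(=O)[C@H](OCc1ccccc1)[C@@H](C)C=O | intermediate
7 | (2R,3R)-3-(benzyloxy)-2-methyl-4-oxopentanoic acid | CC(=O)[C@H](OCc1ccccc1)[C@@H](C)C(=O)O | intermediate
8 | (S)-but-3-en-2-ol | C[C@H](O)C=C | starting material
9 | (S)-but-3-en-2-yl (2R,3R)-3-(benzyloxy)-2-methyl-4-oxopentanoate | CC(=O)[C@H](OCc1ccccc1)[C@@H](C)C(=O)O[C@@H](C)C=C | intermediate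
10 | (1S)-1-(1,2,4-trioxolan-3-yl)ethyl (2R,3R)-3-(benzyloxy)-2-methyl-4-oxopentanoate (ozonide, both epimers at the trioxolane carbon) | CC(=O)[C@H](OCc1ccccc1)[C@@H](C)C(=O)O[C@@H](C)C1OCOO1 | intermediate
11 | (S)-1-oxopropan-2-yl (2R,3R)-3-(benzyloxy)-2-methyl-4-oxopentanoate | CC(=O)[C@H](OCc1ccccc1)[C@@H](C)C(=O)O[C@@H](C)C=O | intermediate
12 | diisopropyl (4S,5S)-2-[(2Z)-but-2-en-1-yl]-1,3,2-dioxaborolane-4,5-dicarboxylate ((S,S)-tartrate Z-crotylboronate) | C/C=C\CB1O[C@H](C(=O)OC(C)C)[C@@H](C(=O)OC(C)C)O1 | intermediate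
13 | (2S,3R,4S)-3-hydroxy-4-methylhex-5-en-2-yl (2R,3R)-3-(benzyloxy)-2-methyl-4-oxopentanoate | CC(=O)[C@H](OCc1ccccc1)[C@@H](C)C(=O)O[C@@H](C)[C@H](O)[C@@H](C)C=C | intermediate
14 | (2S,3R,4S)-3-[(tert-butyldimethylsilyl)oxy]-4-methylhex-5-en-2-yl (2R,3R)-3-(benzyloxy)-2-methyl-4-oxopentanoate | CC(=O)[C@H](OCc1ccccc1)[C@@H](C)C(=O)O[C@@H](C)[C@H](O[Si](C)(C)C(C)(C)C)[C@@H](C)C=C | intermediate
15 | (2S,3R,4R)-3-[(tert-butyldimethylsilyl)oxy]-4-(1,2,4-trioxolan-3-yl)pentan-2-yl (2R,3R)-3-(benzyloxy)-2-methyl-4-oxopentanoate (ozonide, both epimers at the trioxolane carbon) | CC(=O)[C@H](OCc1ccccc1)[C@@H](C)C(=O)O[C@@H](C)[C@H](O[Si](C)(C)C(C)(C)C)[C@@H](C)C1OCOO1 | intermediate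
16 | (2S,3R,4R)-3-[(tert-butyldimethylsilyl)oxy]-4-methyl-5-oxopentan-2-yl (2R,3R)-3-(benzyloxy)-2-methyl-4-oxopentanoate | CC(=O)[C@H](OCc1ccccc1)[C@@H](C)C(=O)O[C@@H](C)[C@H](O[Si](C)(C)C(C)(C)C)[C@@H](C)C=O | intermediate
17 | (3R,4R,5R,6S,7S,8R,9S)-4-(benzyloxy)-8-[(tert-butyldimethylsilyl)oxy]-5,6-dihydroxy-3,5,7,9-tetramethyloxonan-2-one | CC(C)(C)[Si](C)(C)O[C@@H]1[C@@H](C)[C@H](O)[C@@](C)(O)[C@H](OCc2ccccc2)[C@@H](C)C(=O)O[C@H]1C | intermediate
18 | 5,6-O-isopropylidene acetal of 17 (all centres as in 17) | CC(C)(C)[Si](C)(C)O[C@@H]1[C@@H](C)[C@@H]2OC(C)(C)O[C@@]2(C)[C@H](OCc3ccccc3)[C@@H](C)C(=O)O[C@H]1C | intermediate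
19 | C4 alcohol: 18 with OH in place of the benzyloxy group | CC(C)(C)[Si](C)(C)O[C@@H]1[C@@H](C)[C@@H]2OC(C)(C)O[C@@]2(C)[C@H](O)[C@@H](C)C(=O)O[C@H]1C | intermediate
20 | C4 acetate of 19 | CC(C)(C)[Si](C)(C)O[C@@H]1[C@@H](C)[C@@H]2OC(C)(C)O[C@@]2(C)[C@H](OC(C)=O)[C@@H](C)C(=O)O[C@H]1C | intermediate
21 | C8 alcohol: 20 with OH in place of the silyloxy group | O[C@@H]1[C@@H](C)[C@@H]2OC(C)(C)O[C@@]2(C)[C@H](OC(C)=O)[C@@H](C)C(=O)O[C@H]1C | intermediate
22 | heptanal | CCCCCCC=O | starting material
23 | methyl propiolate | C#CC(=O)OC | starting material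
24 | ethyl(3-methoxy-3-oxoprop-1-yn-1-yl)zinc | CC[Zn]C#CC(=O)OC | intermediate
25 | methyl (R)-4-hydroxydec-2-ynoate | CCCCCC[C@@H](O)C#CC(=O)OC | intermediate
26 | methyl (R)-4-[(triethylsilyl)oxy]dec-2-ynoate | CCCCCC[C@@H](O[Si](CC)(CC)CC)C#CC(=O)OC | intermediate
27 | (R)-4-[(triethylsilyl)oxy]dec-2-ynoic acid | CCCCCC[C@@H](O[Si](CC)(CC)CC)C#CC(=O)O | intermediate
28 | C8 ester of 21 with 27 (acetonide and triethylsilyl ether in place) | CCCCCC[C@@H](O[Si](CC)(CC)CC)C#CC(=O)O[C@@H]1[C@@H](C)[C@@H]2OC(C)(C)O[C@@]2(C)[C@H](OC(C)=O)[C@@H](C)C(=O)O[C@H]1C | intermediate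
29 | (3R,4R,5R,6S,7S,8R,9S)-4-acetoxy-5,6-dihydroxy-3,5,7,9-tetramethyl-2-oxooxonan-8-yl (R)-4-hydroxydec-2-ynoate | CCCCCC[C@@H](O)C#CC(=O)O[C@@H]1[C@@H](C)[C@H](O)[C@@](C)(O)[C@H](OC(C)=O)[C@@H](C)C(=O)O[C@H]1C | intermediate
30 | (3R,4R,5R,6S,7S,8R,9S)-4-acetoxy-5,6-dihydroxy-3,5,7,9-tetramethyl-2-oxooxonan-8-yl (2Z,4R)-4-hydroxydec-2-enoate | CCCCCC[C@@H](O)/C=C\C(=O)O[C@@H]1[C@@H](C)[C@H](O)[C@@](C)(O)[C@H](OC(C)=O)[C@@H](C)C(=O)O[C@H]1C | target

**Step count**
Total: 20 steps. Longest linear sequence: 16 steps (steps 1–5, 7–14 and 18–20). Step 6 (the crotylboronate) and steps 15–17 (the side chain) are branches.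

**Three steps most likely to fail, with fallbacks**

Step 10 (SmI2 ring closure). The risks are the entropy of a nine-membered ring, simple reduction or dimerisation of the aldehyde, loss of the α-benzyloxy group, and the wrong diol isomer. The fallback closes the ring by alkene metathesis and introduces the diol by epoxide opening. It sets out from 14: Wittig methylenation of the ketone (Ph3P=CH2, THF, −78 to 0 °C) gives the diene ester (2S,3R,4S)-3-[(tert-butyldimethylsilyl)oxy]-4-methylhex-5-en-2-yl (2R,3R)-3-(benzyloxy)-2,4-dimethylpent-4-enoate F1. Ring-closing metathesis (second-generation Grubbs catalyst, toluene, 80 °C, 1 mM) gives the nine-membered lactone with a Z-configured C5=C6 alkene F2. Epoxidation (m-CPBA, NaHCO3, CH2Cl2) gives the cis-5,6-epoxide F3, with its oxygen on the ring face that carries the C6 oxygen of 17 (separated if both faces react). Acid-catalysed hydrolysis (HClO4 cat., THF/H2O, 0 °C), with water attacking the tertiary C5 with inversion, gives 17, where the route resumes at step 11.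

Step 7 (crotylboration of the α-acyloxy keto-aldehyde). The risks are 1,2-acyl migration, epimerisation of the aldehyde and slow or poorly selective addition next to the ester and ketone. The fallback makes the C6–C10 alcohol separately on an ether-protected lactaldehyde and esterifies afterwards. It sets out from acid 7 and purchased ethyl (S)-lactate (CCOC(=O)[C@H](C)O). The lactate is protected with 4-methoxybenzyl trichloroacetimidate and CSA as ethyl (S)-2-[(4-methoxybenzyl)oxy]propanoate F4, then reduced (i-Bu2AlH, CH2Cl2, −78 °C) to (S)-2-[(4-methoxybenzyl)oxy]propanal F5. Crotylboration with 12 as in step 7 gives (2S,3R,4S)-2-[(4-methoxybenzyl)oxy]-4-methylhex-5-en-3-ol F6. Silylation (TBSOTf, 2,6-lutidine) gives tert-butyl{[(2S,3R,4S)-2-[(4-methoxybenzyl)oxy]-4-methylhex-5-en-3-yl]oxy}dimethylsilane F7, and DDQ (CH2Cl2/pH 7 buffer) releases (2S,3R,4S)-3-[(tert-butyldimethylsilyl)oxy]-4-methylhex-5-en-2-ol F8. Steglich esterification of F8 with 7 (DCC, DMAP) gives 14, where the route resumes at step 9.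

Step 20 (semi-hydrogenation on the complete, unprotected molecule). The risks are over-reduction and closure of the product to a butenolide with loss of the C8 alcohol. The fallback fixes the Z-alkene in the side chain before coupling, so no hydrogenation is run on the full skeleton. It sets out from 26: semi-hydrogenation (H2, Pd/CaCO3 poisoned with Pb(OAc)2, quinoline) gives methyl (2Z,4R)-4-[(triethylsilyl)oxy]dec-2-enoate F9, and saponification (LiOH, THF/H2O, 0 °C) gives (2Z,4R)-4-[(triethylsilyl)oxy]dec-2-enoic acid F10. Esterification with 21 (DCC, DMAP cat., CH2Cl2, −20 °C) gives the C8 Z-enoate ester of 21 F11. Brief treatment with cold aqueous CF3CO2H as in step 19 removes the acetonide and silyl ether and gives 30 directly.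

**Further compounds**
F1 | step 10 | (2S,3R,4S)-3-[(tert-butyldimethylsilyl)oxy]-4-methylhex-5-en-2-yl (2R,3R)-3-(benzyloxy)-2,4-dimethylpent-4-enoate | C=C(C)[C@H](OCc1ccccc1)[C@@H](C)C(=O)O[C@@H](C)[C@H](O[Si](C)(C)C(C)(C)C)[C@@H](C)C=C
F2 | step 10 | nine-membered lactone with a Z C5=C6 alkene (4-benzyloxy, 8-silyloxy, 3,5,7,9-tetramethyl; other centres as in 17) | CC(C)(C)[Si](C)(C)O[C@@H]1[C@@H](C)/C=C(C)\[C@H](OCc2ccccc2)[C@@H](C)C(=O)O[C@H]1C
F3 | step 10 | cis-5,6-epoxide of F2 (oxygen on the face of the C6–O bond of 17) | CC(C)(C)[Si](C)(C)O[C@@H]1[C@@H](C)[C@@H]2O[C@]2(C)[C@H](OCc3ccccc3)[C@@H](C)C(=O)O[C@H]1C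
F4 | step 7 | ethyl (S)-2-[(4-methoxybenzyl)oxy]propanoate | CCOC(=O)[C@H](C)OCc1ccc(OC)cc1
F5 | step 7 | (S)-2-[(4-methoxybenzyl)oxy]propanal | C[C@H](OCc1ccc(OC)cc1)C=O
F6 | step 7 | (2S,3R,4S)-2-[(4-methoxybenzyl)oxy]-4-methylhex-5-en-3-ol | C[C@H](OCc1ccc(OC)cc1)[C@H](O)[C@@H](C)C=C
F7 | step 7 | tert-butyl{[(2S,3R,4S)-2-[(4-methoxybenzyl)oxy]-4-methylhex-5-en-3-yl]oxy}dimethylsilane | C[C@H](OCc1ccc(OC)cc1)[C@H](O[Si](C)(C)C(C)(C)C)[C@@H](C)C=C
F8 | step 7 | (2S,3R,4S)-3-[(tert-butyldimethylsilyl)oxy]-4-methylhex-5-en-2-ol | C[C@H](O)[C@H](O[Si](C)(C)C(C)(C)C)[C@@H](C)C=C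
F9 | step 20 | methyl (2Z,4R)-4-[(triethylsilyl)oxy]dec-2-enoate | CCCCCC[C@@H](O[Si](CC)(CC)CC)/C=C\C(=O)OC
F10 | step 20 | (2Z,4R)-4-[(triethylsilyl)oxy]dec-2-enoic acid | CCCCCC[C@@H](O[Si](CC)(CC)CC)/C=C\C(=O)O
F11 | step 20 | C8 ester of 21 with F10 (acetonide and triethylsilyl ether in place) | CCCCCC[C@@H](O[Si](CC)(CC)CC)/C=C\C(=O)O[C@@H]1[C@@H](C)[C@@H]2OC(C)(C)O[C@@]2(C)[C@H](OC(C)=O)[C@@H](C)C(=O)O[C@H]1C
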